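**Plan**

- Retrosynthesis cuts the two benzoate C–O bonds (O5–C(=O) and O7–C(=O)) first, then takes C7 back to an ester, the C3=C4/O5 unit back to a C4–C5 epoxide, and finally the ring bonds C1–C6 and C2–C3 (Diels–Alder).
- Forward, crotonaldehyde gives a 1-silyloxybutadiene whose [4+2] addition to methyl propiolate forms the only ring. Epoxidation, base-induced epoxide opening, ester reduction and desilylation lead to the racemic trans-triol, and one lipase operation then benzoylates O7 and O5.
- The key step rests on the three unlike hydroxyls of the cyclohexa-1,3-diene ring: primary O7 on the exocyclic C7, secondary O5 on C5 between the sp2 CH C4 and C6, and secondary O6 on C6 between C5 and the fully substituted C1.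
- The trans O5/O6 relationship comes from epoxidation anti to the C6 silyl ether. The absolute (5R,6R) configuration comes from the lipase, which benzoylates O5 of that enantiomer only and leaves the (5S,6S) material as a separable monobenzoate.

Key step: step 7

Remark: target locants are used throughout (C1 carries C7, C5 and C6 carry the ring oxygens); compounds 4 to 9 and 11 are racemic and are drawn as the enantiomer that leads to the target.

**Route**

Step 1
Reactants: 1 (E)-crotonaldehyde
Product: 2 (E)-1-[(tert-butyldimethylsilyl)oxy]buta-1,3-diene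
Conditions: TBSOTf (1.1 equiv), Et3N (1.5 equiv), Et2O, 0 °C → rt
Reagents that add atoms: tert-butyldimethylsilyl trifluoromethanesulfonate, CC(C)(C)[Si](C)(C)OS(=O)(=O)C(F)(F)F
Why: O-silylation of the enal followed by γ-deprotonation with the amine (vinylogous silyl enol ether formation) should give the conjugated silyloxydiene, the E isomer being the one that reacts in the next step.

Step 2
Reactants: 2 (E)-1-[(tert-butyldimethylsilyl)oxy]buta-1,3-diene; 3 methyl propiolate
Product: 4 methyl (±)-6-[(tert-butyldimethylsilyl)oxy]cyclohexa-1,4-diene-1-carboxylate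
Conditions: 3 (1.5 equiv), BHT (cat.), toluene, 80 °C, sealed vessel, base-free work-up
Reagents that add atoms: none
Why: A thermal Diels–Alder reaction of a 1-oxygenated diene with an acetylenic ester closes the six-membered ring with "ortho" regiochemistry (C6–OSi next to C1–CO2Me), and the single stereocentre C6 arises as a racemate.

Step 3
Reactants: 4 methyl (±)-6-[(tert-butyldimethylsilyl)oxy]cyclohexa-1,4-diene-1-carboxylate
Product: 5 methyl (±)-(1R*,2R*,6R*)-2-[(tert-butyldimethylsilyl)oxy]-7-oxabicyclo[4.1.0]hept-3-ene-3-carboxylate (C4–C5 epoxide in target locants, oxygen trans to O6)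
Conditions: mCPBA (1.1 equiv), NaHCO3 (solid), CH2Cl2, 0 °C
Reagents that add atoms: 3-chloroperoxybenzoic acid, OOC(=O)c1cccc(Cl)c1
Why: In this Prilezhaev epoxidation the peracid should attack the isolated C4=C5 alkene in preference to the electron-poor enoate C1=C2 and approach anti to the bulky allylic silyl ether, which sets C4 and C5 trans to O6 (relative configuration, substrate control).

Step 4
Reactants: 5 methyl (±)-(1R*,2R*,6R*)-2-[(tert-butyldimethylsilyl)oxy]-7-oxabicyclo[4.1.0]hept-3-ene-3-carboxylate
Product: 6 methyl (±)-(5R*,6R*)-6-[(tert-butyldimethylsilyl)oxy]-5-hydroxycyclohexa-1,3-diene-1-carboxylate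
Conditions: DBU (0.3 equiv), CH2Cl2, 0 °C → rt, short reaction time
Reagents that add atoms: none
Why: Base-induced vinylogous E1cB opening (γ-deprotonation at C3 of the enoate, then β-elimination of the C4–O bond) gives the conjugated dienoate without touching the C5–O bond, so the trans O5/O6 relationship is kept.

Step 5
Reactants: 6 methyl (±)-(5R*,6R*)-6-[(tert-butyldimethylsilyl)oxy]-5-hydroxycyclohexa-1,3-diene-1-carboxylate
Product: 8 (±)-[(5R*,6R*)-6-[(tert-butyldimethylsilyl)oxy]-5-hydroxycyclohexa-1,3-dien-1-yl]methanol, via hydroxy silyloxy dienal 7 (not isolated)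
Conditions: i-Bu2AlH (3.5 equiv), CH2Cl2, −78 → −20 °C; then aq. KNaC4H4O6 (potassium sodium tartrate), rt
Reagents that add atoms: none
Why: Hydride 1,2-reduction of the dienoate by i-Bu2AlH (one equivalent being consumed by O5–H) passes through the aldehyde to the allylic alcohol, and the cold, non-acidic tartrate work-up avoids ionisation and aromatisation of the dienol.

Step 6
Reactants: 8 (±)-[(5R*,6R*)-6-[(tert-butyldimethylsilyl)oxy]-5-hydroxycyclohexa-1,3-dien-1-yl]methanol
Product: 9 (±)-(5R*,6R*)-5,6-dihydroxycyclohexa-1,3-diene-1-methanol (racemic trans-triol)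
Conditions: Bu4NF (1.2 equiv), THF, 0 °C → rt; concentration and direct chromatography on Et3N-deactivated SiO2
Reagents that add atoms: none
Why: Fluoride-mediated cleavage of the silyl ether, driven by Si–F bond formation, takes place in a non-acidic medium in which the dehydration-prone dienetriol should survive.

Step 7
Reactants: 9 (±)-(5R*,6R*)-5,6-dihydroxycyclohexa-1,3-diene-1-methanol; 10 vinyl benzoate
Product: 12 [(5R,6R)-5-(benzoyloxy)-6-hydroxycyclohexa-1,3-dien-1-yl]methyl benzoate, via racemic 7-monobenzoate 11 (not isolated)
Conditions: Burkholderia cepacia lipase immobilised on diatomaceous earth, 10 (3 equiv), t-BuOMe/THF, 4 Å molecular sieves, 35 °C; stopped by chiral HPLC control when the (5R,6R) half of 11 is consumed; filtration, SiO2 chromatography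
Reagents that add atoms: none
Why: The active-site serine of the lipase (Ser-His-Asp triad) is benzoylated by vinyl benzoate, irreversibly because the vinyl alcohol released tautomerises to acetaldehyde, and the acyl-enzyme passes benzoyl first to the exposed primary O7 of both enantiomers (giving 11) and then to the secondary O5 of the (5R,6R) enantiomer only. The closest known reaction type is the lipase-catalysed acylative kinetic resolution of trans-cycloalkane-1,2-diols and cyclic secondary allylic alcohols with vinyl esters, governed by the empirical large/medium-substituent model of the alcohol pocket. No ring is closed and no stereocentre is created; C5 and C6 are formed as a racemic trans pair in steps 2 and 3 and the enzyme only selects the (5R,6R) pair. Enantioselectivity at O5 is expected because in the (5R) carbinol the branched C6 and the flat C4H= fit the large and medium sites as in the fast-reacting (R,R)-diols, whereas the (5S) carbinol would have to exchange them. Site selectivity between O5 and O6 is secured by the substrate, since O6 is flanked by C5 and the fully substituted C1 and offers two large groups to the pocket in either enantiomer. The (5S,6S) 7-monobenzoate that remains is more polar than the dibenzoate and is removed by chromatography.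

**Compound list**

1 | (E)-crotonaldehyde | C/C=C/C=O | starting material
2 | (E)-1-[(tert-butyldimethylsilyl)oxy]buta-1,3-diene | C=C/C=C/O[Si](C)(C)C(C)(C)C | intermediate
3 | methyl propiolate | C#CC(=O)OC | starting material
4 | methyl (±)-6-[(tert-butyldimethylsilyl)oxy]cyclohexa-1,4-diene-1-carboxylate (6S enantiomer drawn) | COC(=O)C1=CCC=C[C@@H]1O[Si](C)(C)C(C)(C)C | intermediate
5 | methyl (±)-(1R*,2R*,6R*)-2-[(tert-butyldimethylsilyl)oxy]-7-oxabicyclo[4.1.0]hept-3-ene-3-carboxylate (epoxide anti to the silyloxy group; 1R,2R,6R drawn) | COC(=O)C1=CC[C@H]2O[C@H]2[C@@H]1O[Si](C)(C)C(C)(C)C | intermediate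
6 | methyl (±)-(5R*,6R*)-6-[(tert-butyldimethylsilyl)oxy]-5-hydroxycyclohexa-1,3-diene-1-carboxylate (trans; 5R,6R drawn) | COC(=O)C1=CC=C[C@@H](O)[C@@H]1O[Si](C)(C)C(C)(C)C | intermediate
7 | (±)-(5R*,6R*)-6-[(tert-butyldimethylsilyl)oxy]-5-hydroxycyclohexa-1,3-diene-1-carbaldehyde (formed in the flask, not isolated) | O=CC1=CC=C[C@@H](O)[C@@H]1O[Si](C)(C)C(C)(C)C | intermediate
8 | (±)-[(5R*,6R*)-6-[(tert-butyldimethylsilyl)oxy]-5-hydroxycyclohexa-1,3-dien-1-yl]methanol | OCC1=CC=C[C@@H](O)[C@@H]1O[Si](C)(C)C(C)(C)C | intermediate
9 | (±)-(5R*,6R*)-5,6-dihydroxycyclohexa-1,3-diene-1-methanol (racemic trans-triol; 5R,6R drawn) | OCC1=CC=C[C@@H](O)[C@@H]1O | intermediate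
10 | vinyl benzoate | C=COC(=O)c1ccccc1 | starting material
11 | (±)-[(5R*,6R*)-5,6-dihydroxycyclohexa-1,3-dien-1-yl]methyl benzoate (7-monobenzoate, formed in the flask, not isolated; 5R,6R drawn) | O=C(OCC1=CC=C[C@@H](O)[C@@H]1O)c1ccccc1 | intermediate
12 | [(5R,6R)-5-(benzoyloxy)-6-hydroxycyclohexa-1,3-dien-1-yl]methyl benzoate (CNP0113836.1) | O=C(OCC1=CC=C[C@@H](OC(=O)c2ccccc2)[C@@H]1O)c1ccccc1 | target

**Step count**

Total steps: 7. Longest linear sequence: 7 (from crotonaldehyde 1 to 12).

**Steps most likely to fail**

Step 7. Benzoyl transfer to the secondary O5 may be too slow or not enantioselective enough, and on long reaction times benzoyl may migrate from O5 to O6. The fallback sets out from silyl ether 8, in which O6 is still blocked, provided the silyl group has stayed on O6. Chemical benzoylation of O7 and O5 (BzCl, pyridine, cat. DMAP, CH2Cl2, 0 °C) should give the racemic 6-O-silyl 5,7-dibenzoate F1. Desilylation with HF·pyridine in THF/pyridine at 0 °C (an acidic fluoride source, chosen so that the O5 benzoate does not move to the freed O6) should then give the racemate, that is 12 together with its (5S,6S)-dibenzoate enantiomer F2. Preparative HPLC on an amylose tris(3,5-dimethylphenylcarbamate) phase removes F2 and comes back to the route at 12.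

Step 2. At the temperature the cycloaddition needs, silanol may be lost from the adduct (aromatisation to methyl benzoate), and the diene may polymerise. The fallback sets out from diene 2 and uses methyl acrylate as dienophile (toluene, 80 °C), giving methyl cis-2-[(tert-butyldimethylsilyl)oxy]cyclohex-3-ene-1-carboxylate F3, a cyclohexene that cannot aromatise by simple elimination. The C1=C2 unsaturation is then introduced in the cold: enolate formation and selenenylation (LiN(i-Pr)2, THF, −78 °C; PhSeBr) should give the α-phenylselanyl ester F4. Oxidation (H2O2, pyridine, CH2Cl2, 0 °C) should then trigger selenoxide syn-elimination away from the oxygen-bearing carbon, which comes back to the route at 4.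

Step 6. The dienetriol may dehydrate to aromatic products during deprotection, or be lost while it is separated from the ammonium salts. The fallback sets out from 6 and reverses the order of the last two operations. Desilylation at the stage of the conjugated ester (Bu4NF, THF, 0 °C) should give methyl (5R*,6R*)-5,6-dihydroxycyclohexa-1,3-diene-1-carboxylate F5, which is extractable and less prone to ionisation. Reduction with i-Bu2AlH (5 equiv, THF, −78 → 0 °C) then passes through the dihydroxy dienal F6 in the flask. A non-aqueous work-up (MeOH, then Na2SO4·10H2O, filtration) delivers the triol free of ammonium salts and comes back to the route at 9.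

**Further compounds**

F1 | step 7 | (±)-[(5R*,6R*)-5-(benzoyloxy)-6-[(tert-butyldimethylsilyl)oxy]cyclohexa-1,3-dien-1-yl]methyl benzoate | O=C(OCC1=CC=C[C@@H](OC(=O)c2ccccc2)[C@@H]1O[Si](C)(C)C(C)(C)C)c1ccccc1
F2 | step 7 | [(5S,6S)-5-(benzoyloxy)-6-hydroxycyclohexa-1,3-dien-1-yl]methyl benzoate (enantiomer of 12, formed with it as the racemate) | O=C(OCC1=CC=C[C@H](OC(=O)c2ccccc2)[C@H]1O)c1ccccc1
F3 | step 2 | methyl (±)-cis-2-[(tert-butyldimethylsilyl)oxy]cyclohex-3-ene-1-carboxylate | COC(=O)[C@@H]1CCC=C[C@@H]1O[Si](C)(C)C(C)(C)C
F4 | step 2 | methyl (±)-1-(phenylselanyl)-2-[(tert-butyldimethylsilyl)oxy]cyclohex-3-ene-1-carboxylate (selenium trans to the silyloxy group drawn) | COC(=O)[C@]1([Se]c2ccccc2)CCC=C[C@@H]1O[Si](C)(C)C(C)(C)C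
F5 | step 6 | methyl (±)-(5R*,6R*)-5,6-dihydroxycyclohexa-1,3-diene-1-carboxylate | COC(=O)C1=CC=C[C@@H](O)[C@@H]1O
F6 | step 6 | (±)-(5R*,6R*)-5,6-dihydroxycyclohexa-1,3-diene-1-carbaldehyde | O=CC1=CC=C[C@@H](O)[C@@H]1O
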